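**Direct plan and its weak points**

A direct plan would build the β-benzyl lactone A1 (Stobbe condensation, asymmetric hydrogenation, ester reduction) and attach ring A by aldol addition and elimination, which would give the benzylidene lactone A2.
To oxygenate C3 it would then open ring C to a Weinreb amide, silylate C5–OH, reduce in two steps to the allylic alcohol A3, epoxidise under tartrate control to A4, open the oxirane with hydride, oxidise C2 back to the acid in two steps, close ring C again and debenzylate.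
Weak point 1, the opening of ring C and its later re-closure: about seven protecting-group and redox operations would form no bond of the skeleton and serve only to lend the epoxidation a CH2OH handle.
Weak point 2, the epoxidation of A3: the catalyst would have to override the branched, stereogenic C4 substituent on the alkene, and the product A4 is a p-alkoxyphenyl oxirane that ionises easily on Lewis-acidic titanium.
Weak point 3, the reductive opening of A4: hydride would have to displace the benzylic C–O bond while the Lewis-acidic aluminium reagent can ionise it first and trigger hydride or aryl shifts, so the quaternary carbinol would rest on two fragile steps set long after C4.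

**Retrosynthetic overview of the new route**

The cut goes through the C3–C4 bond of lactone ring C, the bond that joins the two C6–C3 halves and carries both stereocentres (quaternary carbinol C3, tertiary C4).
An Ireland–Claisen rearrangement of ester 12 (racemic ring A acid 11 plus ring B allylic alcohol 6) would form this bond and set C3 and C4 together, by chirality transfer from the S carbinol of (S)-but-3-yn-2-ol through a lithium-chelated Z ketene acetal and a Z alkene in one chair.
Rings A and B are bought as benzylic alcohols; ring C closes last, when the propenyl group left by the rearrangement is cut to C5–OH and lactonises onto the C2 acid.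
C2 stays at the acid level throughout and the C3 oxygen rides in from the start as a benzyl ether, so no lactone is opened and re-closed, no oxirane is made or reduced, and one hydrogenolysis frees all three hydroxyls.

Key step: step 9

Remark: lactone numbering is O1, C2 (C=O), C3 (carbinol), C4, C5; ring A is the guaiacyl ring on the C3 benzyl group, ring B the syringyl ring on the C4 benzyl group, ring C the lactone. (S)-But-3-yn-2-ol is assumed to be used in high enantiomeric purity, since it is the only source of absolute configuration.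

**Route**

Step 1
Reactants: 1 4-(hydroxymethyl)-2,6-dimethoxyphenol (syringyl alcohol)
Product: 2 [4-(benzyloxy)-3,5-dimethoxyphenyl]methanol
Conditions: BnBr (1.05 equiv), K2CO3, DMF, rt
Reagents that add atoms: benzyl bromide, BrCc1ccccc1
Why: Williamson etherification in which carbonate deprotonates only the phenol, so the benzylic alcohol should stay free.

Step 2
Reactants: 2 [4-(benzyloxy)-3,5-dimethoxyphenyl]methanol
Product: 3 2-(benzyloxy)-5-(bromomethyl)-1,3-dimethoxybenzene
Conditions: PBr3 (0.4 equiv), Et2O, 0 °C; aq. NaHCO3; used crude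
Reagents that add atoms: phosphorus tribromide, BrP(Br)Br
Why: Nucleophilic substitution of the phosphite ester of the electron-rich benzylic alcohol by bromide at 0 °C should leave the aryl benzyl ether intact.

Step 3
Reactants: 3 2-(benzyloxy)-5-(bromomethyl)-1,3-dimethoxybenzene; 4 (2S)-but-3-yn-2-ol
Product: 5 (2S)-5-[4-(benzyloxy)-3,5-dimethoxyphenyl]pent-3-yn-2-ol
Conditions: 4, EtMgBr (2.1 equiv), THF, 0 °C to rt; CuBr·SMe2 (10 mol %), then 3, 50 °C; aq. NH4Cl
Reagents that add atoms: none
Why: Copper-catalysed alkylation of the alkynylmagnesium bromide by the benzylic bromide should form the C(sp)–CH2 bond, the magnesium alkoxide being inert to alkylation and the carbinol centre untouched.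

Step 4
Reactants: 5 (2S)-5-[4-(benzyloxy)-3,5-dimethoxyphenyl]pent-3-yn-2-ol
Product: 6 (2S,3Z)-5-[4-(benzyloxy)-3,5-dimethoxyphenyl]pent-3-en-2-ol
Conditions: H2 (1 atm), Pd/CaCO3 poisoned with Pb(OAc)2 (Lindlar catalyst), quinoline, EtOAc, rt, stopped after 1 equiv of H2
Reagents that add atoms: none
Why: Lindlar semihydrogenation adds both hydrogens to one face of the alkyne and so should give the Z alkene, while the poisoned catalyst neither cleaves the benzyl ether nor reduces the alkene further.

Step 5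
Reactants: 7 [4-(benzyloxy)-3-methoxyphenyl]methanol
Product: 8 1-(benzyloxy)-4-(bromomethyl)-2-methoxybenzene
Conditions: PBr3 (0.4 equiv), Et2O, 0 °C; aq. NaHCO3; used crude
Reagents that add atoms: phosphorus tribromide, BrP(Br)Br
Why: The same substitution of a benzylic alcohol by bromide as in step 2 should give the bromide, which is used at once because it does not store well.

Step 6
Reactants: 9 methyl 2-(benzyloxy)acetate; 8 1-(benzyloxy)-4-(bromomethyl)-2-methoxybenzene
Product: 10 methyl 2-(benzyloxy)-3-[4-(benzyloxy)-3-methoxyphenyl]propanoate (racemic)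
Conditions: LiN(SiMe3)2 (1.1 equiv), THF, −78 °C; then 8, DMPU, −78 to −40 °C; aq. NH4Cl
Reagents that add atoms: none
Why: SN2 alkylation of the lithium enolate of the glycolate ester by the reactive benzylic bromide; the new centre needs no control because it is made planar again in step 9.

Step 7
Reactants: 10 methyl 2-(benzyloxy)-3-[4-(benzyloxy)-3-methoxyphenyl]propanoate
Product: 11 2-(benzyloxy)-3-[4-(benzyloxy)-3-methoxyphenyl]propanoic acid (racemic)
Conditions: LiOH·H2O (3 equiv), THF/MeOH/H2O, rt; then 1 M HCl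
Reagents that add atoms: lithium hydroxide, [Li+].[OH-]
Why: Saponification (acyl substitution by hydroxide) of the methyl ester, to which the three ether groups are inert.

Step 8
Reactants: 6 (2S,3Z)-5-[4-(benzyloxy)-3,5-dimethoxyphenyl]pent-3-en-2-ol; 11 2-(benzyloxy)-3-[4-(benzyloxy)-3-methoxyphenyl]propanoic acid
Product: 12 (2S,3Z)-5-[4-(benzyloxy)-3,5-dimethoxyphenyl]pent-3-en-2-yl 2-(benzyloxy)-3-[4-(benzyloxy)-3-methoxyphenyl]propanoate (both epimers at the acyl α-carbon)
Conditions: DCC (1.2 equiv), DMAP (0.1 equiv), CH2Cl2, 0 °C to rt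
Reagents that add atoms: none
Why: Steglich esterification acylates the carbinol oxygen without breaking its C–O bond, so the S configuration and the Z alkene are kept, and the two α-epimers are carried on together because step 9 converges them.

Step 9
Reactants: 12 (2S,3Z)-5-[4-(benzyloxy)-3,5-dimethoxyphenyl]pent-3-en-2-yl 2-(benzyloxy)-3-[4-(benzyloxy)-3-methoxyphenyl]propanoate
Product: 15 (2S,3S,4E)-2-(benzyloxy)-2-{[4-(benzyloxy)-3-methoxyphenyl]methyl}-3-{[4-(benzyloxy)-3,5-dimethoxyphenyl]methyl}hex-4-enoic acid, via silyl ketene acetal 13 (not isolated), via trimethylsilyl ester 14 (not isolated)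
Conditions: LiN(iPr)2 (1.3 equiv), THF, −78 °C; Me3SiCl/Et3N, −78 °C to rt, then 50 °C; 1 M HCl
Reagents that add atoms: none
Why: LiN(iPr)2 removes the single α-hydrogen of either epimer of 12, lithium held between the enolate oxygen and the α-benzyloxy oxygen fixes the enolate geometry, and silylation gives the (Z)-ketene acetal 13 (Me3SiO cis to BnO), which on warming undergoes a concerted suprafacial [3,3]-sigmatropic shift through a chair transition state to silyl ester 14, hydrolysed on work-up to acid 15. The closest known reaction type is the chelation-controlled Ireland–Claisen rearrangement of O-alkyl lactate and glycolate esters of secondary allylic alcohols, which gives α-alkoxy acids with transfer of chirality from the carbinol carbon. No ring is closed: the step forms the C3–C4 bond between the two C6–C3 halves and leaves ring C to close in step 10. C4 is set by the S carbinol centre, because in the chair its methyl group must lie equatorial to avoid a 1,3-diaxial clash with the axial CH2 of the Z alkene, so the ketene acetal meets one face of the alkene only and the new alkene is E; C3 is set relative to C4 by the geometry of 13, which places BnO equatorial and the ring A benzyl group axial, anti to the axial ring B benzyl group, and this is the (2S,3S) arrangement in which the oxygen on C3 ends cis to the C4 benzyl group in the lactone. The step needs a single ketene acetal geometry and chair over boat, which lithium chelation in THF and the open-chain ester should secure, and it needs the ester α-hydrogen to be removed before the doubly activated ring B CH2, which its far greater acidity at −78 °C should secure.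

Step 10
Reactants: 15 (2S,3S,4E)-2-(benzyloxy)-2-{[4-(benzyloxy)-3-methoxyphenyl]methyl}-3-{[4-(benzyloxy)-3,5-dimethoxyphenyl]methyl}hex-4-enoic acid
Product: 18 (3S,4S)-3-(benzyloxy)-3-{[4-(benzyloxy)-3-methoxyphenyl]methyl}-4-{[4-(benzyloxy)-3,5-dimethoxyphenyl]methyl}oxolan-2-one, via oxo acid 16 (not isolated), via hydroxy acid 17 (not isolated)
Conditions: O3, CH2Cl2/MeOH, −78 °C, stopped at the first excess of O3; NaBH4, −78 to 0 °C; then 2 M HCl, rt
Reagents that add atoms: ozone, [O-][O+]=O
Why: Ozonolysis with borohydride work-up should cut the propenyl group to C5–OH (the alkene reacts far faster with ozone than the alkoxyarenes, and the cold hydride reduces the aldehyde before C4 can epimerise), and acid then closes ring C by 5-exo-trig lactonisation of the γ-hydroxy acid.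

Step 11
Reactants: 18 (3S,4S)-3-(benzyloxy)-3-{[4-(benzyloxy)-3-methoxyphenyl]methyl}-4-{[4-(benzyloxy)-3,5-dimethoxyphenyl]methyl}oxolan-2-one
Product: 19 (3S,4S)-3-hydroxy-3-[(4-hydroxy-3-methoxyphenyl)methyl]-4-[(4-hydroxy-3,5-dimethoxyphenyl)methyl]oxolan-2-one (CNP0315014.1)
Conditions: H2 (1 atm), Pd(OH)2/C, EtOAc/EtOH, rt
Reagents that add atoms: none
Why: Hydrogenolysis should cleave the three O–CH2Ph bonds (two aryl benzyl ethers and the tertiary alkyl benzyl ether), while the C3–O bond is only homobenzylic, the lactone C5–O bond is not benzylic and no stereocentre is touched.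

**Compound list**

1 | 4-(hydroxymethyl)-2,6-dimethoxyphenol (syringyl alcohol) | COc1cc(CO)cc(OC)c1O | starting material
2 | [4-(benzyloxy)-3,5-dimethoxyphenyl]methanol | OCc1cc(OC)c(OCc2ccccc2)c(OC)c1 | intermediate
3 | 2-(benzyloxy)-5-(bromomethyl)-1,3-dimethoxybenzene | BrCc1cc(OC)c(OCc2ccccc2)c(OC)c1 | intermediate
4 | (2S)-but-3-yn-2-ol | C[C@H](O)C#C | starting material
5 | (2S)-5-[4-(benzyloxy)-3,5-dimethoxyphenyl]pent-3-yn-2-ol | C[C@H](O)C#CCc1cc(OC)c(OCc2ccccc2)c(OC)c1 | intermediate
6 | (2S,3Z)-5-[4-(benzyloxy)-3,5-dimethoxyphenyl]pent-3-en-2-ol | C[C@H](O)/C=C\Cc1cc(OC)c(OCc2ccccc2)c(OC)c1 | intermediate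
7 | [4-(benzyloxy)-3-methoxyphenyl]methanol | OCc1ccc(OCc2ccccc2)c(OC)c1 | starting material
8 | 1-(benzyloxy)-4-(bromomethyl)-2-methoxybenzene | BrCc1ccc(OCc2ccccc2)c(OC)c1 | intermediate
9 | methyl 2-(benzyloxy)acetate | COC(=O)COCc1ccccc1 | starting material
10 | methyl 2-(benzyloxy)-3-[4-(benzyloxy)-3-methoxyphenyl]propanoate (racemic) | COC(=O)C(OCc1ccccc1)Cc1ccc(OCc2ccccc2)c(OC)c1 | intermediate
11 | 2-(benzyloxy)-3-[4-(benzyloxy)-3-methoxyphenyl]propanoic acid (racemic) | OC(=O)C(OCc1ccccc1)Cc1ccc(OCc2ccccc2)c(OC)c1 | intermediate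
12 | (2S,3Z)-5-[4-(benzyloxy)-3,5-dimethoxyphenyl]pent-3-en-2-yl 2-(benzyloxy)-3-[4-(benzyloxy)-3-methoxyphenyl]propanoate (both epimers at the acyl α-carbon) | C[C@H](OC(=O)C(OCc1ccccc1)Cc1ccc(OCc2ccccc2)c(OC)c1)/C=C\Cc1cc(OC)c(OCc2ccccc2)c(OC)c1 | intermediate
13 | {[(1Z)-2-(benzyloxy)-3-[4-(benzyloxy)-3-methoxyphenyl]-1-{[(2S,3Z)-5-[4-(benzyloxy)-3,5-dimethoxyphenyl]pent-3-en-2-yl]oxy}prop-1-en-1-yl]oxy}trimethylsilane (silyl ketene acetal of 12, Me3SiO cis to BnO) | C[C@H](O/C(O[Si](C)(C)C)=C(/OCc1ccccc1)Cc1ccc(OCc2ccccc2)c(OC)c1)/C=C\Cc1cc(OC)c(OCc2ccccc2)c(OC)c1 | intermediate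
14 | trimethylsilyl (2S,3S,4E)-2-(benzyloxy)-2-{[4-(benzyloxy)-3-methoxyphenyl]methyl}-3-{[4-(benzyloxy)-3,5-dimethoxyphenyl]methyl}hex-4-enoate | C[Si](C)(C)OC(=O)[C@](OCc1ccccc1)(Cc1ccc(OCc2ccccc2)c(OC)c1)[C@@H](Cc1cc(OC)c(OCc2ccccc2)c(OC)c1)/C=C/C | intermediate
15 | (2S,3S,4E)-2-(benzyloxy)-2-{[4-(benzyloxy)-3-methoxyphenyl]methyl}-3-{[4-(benzyloxy)-3,5-dimethoxyphenyl]methyl}hex-4-enoic acid | OC(=O)[C@](OCc1ccccc1)(Cc1ccc(OCc2ccccc2)c(OC)c1)[C@@H](Cc1cc(OC)c(OCc2ccccc2)c(OC)c1)/C=C/C | intermediate
16 | (2S,3R)-2-(benzyloxy)-2-{[4-(benzyloxy)-3-methoxyphenyl]methyl}-3-{[4-(benzyloxy)-3,5-dimethoxyphenyl]methyl}-4-oxobutanoic acid | OC(=O)[C@](OCc1ccccc1)(Cc1ccc(OCc2ccccc2)c(OC)c1)[C@@H](Cc1cc(OC)c(OCc2ccccc2)c(OC)c1)C=O | intermediate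
17 | (2S,3S)-2-(benzyloxy)-2-{[4-(benzyloxy)-3-methoxyphenyl]methyl}-3-{[4-(benzyloxy)-3,5-dimethoxyphenyl]methyl}-4-hydroxybutanoic acid | OC(=O)[C@](OCc1ccccc1)(Cc1ccc(OCc2ccccc2)c(OC)c1)[C@@H](Cc1cc(OC)c(OCc2ccccc2)c(OC)c1)CO | intermediate
18 | (3S,4S)-3-(benzyloxy)-3-{[4-(benzyloxy)-3-methoxyphenyl]methyl}-4-{[4-(benzyloxy)-3,5-dimethoxyphenyl]methyl}oxolan-2-one | COc1cc(C[C@@]2(OCc3ccccc3)C(=O)OC[C@@H]2Cc2cc(OC)c(OCc3ccccc3)c(OC)c2)ccc1OCc1ccccc1 | intermediate
19 | (3S,4S)-3-hydroxy-3-[(4-hydroxy-3-methoxyphenyl)methyl]-4-[(4-hydroxy-3,5-dimethoxyphenyl)methyl]oxolan-2-one (CNP0315014.1) | COc1cc(C[C@@]2(O)C(=O)OC[C@@H]2Cc2cc(OC)c(O)c(OC)c2)ccc1O | target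

**Step count and risks**

Total step count: 11. Longest linear sequence: 8 steps (steps 1, 2, 3, 4, 8, 9, 10, 11).

Steps most likely to fail:

Step 9 (Ireland–Claisen rearrangement). Loss of the lithium chelate or a competing boat pathway would erode the C3/C4 relationship, and the crowded, fully substituted ketene acetal may rearrange slowly and decompose by ketene loss. The fallback sets out from 6 and builds the quaternary centre afterwards by alkylation instead of in the rearrangement. Alcohol 6 would be esterified (DCC, DMAP) with purchased 2-(benzyloxy)acetic acid F1 to the glycolate ester F2. Its chelation-controlled Ireland–Claisen rearrangement (LiN(iPr)2, Me3SiCl, THF, −78 °C to rt), the best-precedented form of this reaction, would pass through the (Z)-silyl ketene acetal F3 and the silyl ester F4 to the acid F5, with C4 set by the same chirality transfer. Ozonolysis with NaBH4 work-up would give the oxo acid F6 and then the hydroxy acid F7, which acid would close to the lactone F8. Deprotonation of F8 (LiN(SiMe3)2, THF, −78 °C) and alkylation with bromide 8 on the face anti to the C4 benzyl group would place BnO cis to it and come back to the route at 18.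

Step 10 (ozonolysis, reduction, lactonisation). Ozone may attack the electron-rich rings A and B or the benzylic ether CH2 groups, and the α-branched aldehyde may epimerise at C4 before it is reduced. The fallback sets out from 15 and replaces the electrophilic oxidant by an osmium-catalysed dihydroxylation and glycol cleavage, which does not touch arenes. The sodium salt of 15 (NaHCO3, dioxane/H2O) would be dihydroxylated with OsO4 (cat.) to the diol F9 and cleaved in the same flask by NaIO4, and the sequence comes back to the route at 16, which is reduced and lactonised as in step 10.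

Step 6 (alkylation of the glycolate ester enolate). The enolate may self-condense or shift its O-benzyl group to carbon faster than it is alkylated, and part of the bromide may be lost to dialkylation. The fallback sets out from 8 and uses a stabilised malonate nucleophile. Purchased diethyl 2-(benzyloxy)propanedioate F10 (NaH, THF/DMF) would be alkylated by 8 to the diester F11, saponified (KOH, EtOH/H2O; HCl) to the diacid F12 and decarboxylated in hot toluene, which comes back to the route at 11.

**Further compounds**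

F1 | step 9 | 2-(benzyloxy)acetic acid | OC(=O)COCc1ccccc1
F2 | step 9 | (2S,3Z)-5-[4-(benzyloxy)-3,5-dimethoxyphenyl]pent-3-en-2-yl 2-(benzyloxy)acetate | C[C@H](OC(=O)COCc1ccccc1)/C=C\Cc1cc(OC)c(OCc2ccccc2)c(OC)c1
F3 | step 9 | {[(1Z)-2-(benzyloxy)-1-{[(2S,3Z)-5-[4-(benzyloxy)-3,5-dimethoxyphenyl]pent-3-en-2-yl]oxy}ethenyl]oxy}trimethylsilane (silyl ketene acetal of F2, Me3SiO cis to BnO) | C[C@H](O/C(O[Si](C)(C)C)=C/OCc1ccccc1)/C=C\Cc1cc(OC)c(OCc2ccccc2)c(OC)c1
F4 | step 9 | trimethylsilyl (2S,3S,4E)-2-(benzyloxy)-3-{[4-(benzyloxy)-3,5-dimethoxyphenyl]methyl}hex-4-enoate | C[Si](C)(C)OC(=O)[C@@H](OCc1ccccc1)[C@@H](Cc1cc(OC)c(OCc2ccccc2)c(OC)c1)/C=C/C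
F5 | step 9 | (2S,3S,4E)-2-(benzyloxy)-3-{[4-(benzyloxy)-3,5-dimethoxyphenyl]methyl}hex-4-enoic acid | OC(=O)[C@@H](OCc1ccccc1)[C@@H](Cc1cc(OC)c(OCc2ccccc2)c(OC)c1)/C=C/C
F6 | step 9 | (2S,3R)-2-(benzyloxy)-3-{[4-(benzyloxy)-3,5-dimethoxyphenyl]methyl}-4-oxobutanoic acid | OC(=O)[C@@H](OCc1ccccc1)[C@@H](Cc1cc(OC)c(OCc2ccccc2)c(OC)c1)C=O
F7 | step 9 | (2S,3S)-2-(benzyloxy)-3-{[4-(benzyloxy)-3,5-dimethoxyphenyl]methyl}-4-hydroxybutanoic acid | OC(=O)[C@@H](OCc1ccccc1)[C@@H](Cc1cc(OC)c(OCc2ccccc2)c(OC)c1)CO
F8 | step 9 | (3S,4S)-3-(benzyloxy)-4-{[4-(benzyloxy)-3,5-dimethoxyphenyl]methyl}oxolan-2-one | O=C1OC[C@H](Cc2cc(OC)c(OCc3ccccc3)c(OC)c2)[C@@H]1OCc1ccccc1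
F9 | step 10 | (2S,3S)-2-(benzyloxy)-2-{[4-(benzyloxy)-3-methoxyphenyl]methyl}-3-{[4-(benzyloxy)-3,5-dimethoxyphenyl]methyl}-4,5-dihydroxyhexanoic acid (mixture at C4 and C5, sodium salt in the flask) | OC(=O)[C@](OCc1ccccc1)(Cc1ccc(OCc2ccccc2)c(OC)c1)[C@@H](Cc1cc(OC)c(OCc2ccccc2)c(OC)c1)C(O)C(C)O
F10 | step 6 | diethyl 2-(benzyloxy)propanedioate | CCOC(=O)C(OCc1ccccc1)C(=O)OCC
F11 | step 6 | diethyl 2-(benzyloxy)-2-{[4-(benzyloxy)-3-methoxyphenyl]methyl}propanedioate | CCOC(=O)C(Cc1ccc(OCc2ccccc2)c(OC)c1)(OCc1ccccc1)C(=O)OCC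
F12 | step 6 | 2-(benzyloxy)-2-{[4-(benzyloxy)-3-methoxyphenyl]methyl}propanedioic acid | OC(=O)C(Cc1ccc(OCc2ccccc2)c(OC)c1)(OCc1ccccc1)C(=O)O
A1 | direct plan | (4R)-4-{[4-(benzyloxy)-3,5-dimethoxyphenyl]methyl}oxolan-2-one | O=C1OC[C@H](Cc2cc(OC)c(OCc3ccccc3)c(OC)c2)C1
A2 | direct plan | (3E,4R)-3-{[4-(benzyloxy)-3-methoxyphenyl]methylidene}-4-{[4-(benzyloxy)-3,5-dimethoxyphenyl]methyl}oxolan-2-one | O=C1OC[C@H](Cc2cc(OC)c(OCc3ccccc3)c(OC)c2)/C1=C\c4ccc(OCc5ccccc5)c(OC)c4
A3 | direct plan | (2E)-2-[(2R)-1-[4-(benzyloxy)-3,5-dimethoxyphenyl]-3-[(tert-butyldimethylsilyl)oxy]propan-2-yl]-3-[4-(benzyloxy)-3-methoxyphenyl]prop-2-en-1-ol | OC/C(=C/c1ccc(OCc2ccccc2)c(OC)c1)[C@@H](Cc1cc(OC)c(OCc2ccccc2)c(OC)c1)CO[Si](C)(C)C(C)(C)C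
A4 | direct plan | [(2S,3S)-3-[4-(benzyloxy)-3-methoxyphenyl]-2-[(2S)-1-[4-(benzyloxy)-3,5-dimethoxyphenyl]-3-[(tert-butyldimethylsilyl)oxy]propan-2-yl]oxiran-2-yl]methanol | OC[C@@]1(O[C@H]1c2ccc(OCc3ccccc3)c(OC)c2)[C@@H](Cc2cc(OC)c(OCc3ccccc3)c(OC)c2)CO[Si](C)(C)C(C)(C)C
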